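Over 2.0 h, target wears away for as long as it stands beside free base, so the question for each flask is how long its target has stood there.

| flask | electrophile | nucleophile | free base | time | remark |
|---|---|---|---|---|---|
| south-east | 0.10 M | 0.250 M | 0.120 M (fed, over 80 min) | 2.0 h | all else is in the flask from the start; the feed brings no volume worth counting |
| north-east | 0.10 M (fed, over 80 min) | 0.250 M | 0.120 M | 2.0 h | all else is in the flask from the start; the feed brings no volume worth counting |
| south-west | 0.10 M | 0.250 M | 0.120 M | 2.0 h | everything together at the start |

* the best flask by share of target in target plus over-reaction product; "all alike" if 1.5 percentage points covers them all (south-east / north-east / south-west / all alike)
* share of target in target plus over-reaction product at the end, south-east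
* share of target in target plus over-reaction product at the end, north-east
* share of target in target plus over-reaction product at the end, south-west

    electrophile + nucleophile → acid set free + target (k1 = 0.068 /M/min)
    electrophile + acid set free → side product (k2 = 2.3 /M/min)
    free base + target → over-reaction product (k3 = 0.042 /M/min)
    nucleophile + acid set free ⇌ protonated nucleophile, settled at all times (K4 = 10000 /M)
    acid set free → by-product carried off (k5 = 0.017 /min)
    acid set free + free base ⇌ salt of the base (K6 = 10 /M, k6 = 3.9 /M/min)

The wear is the over-reaction step, free base plus target, with constant 0.042 /M/min. The nucleophile holds the acid set free far more firmly than the free base does, 2500 against 1.2 as equilibrium constant times starting concentration, so we take the free base as staying near its charge. Target is then lost in a pseudo-first-order way, and we name the wear rate, the step's constant times the charge of free base: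

wear rate = 0.00504 /min

share of target ≈ exp(−wear rate × mean age of the target)

Now we solve the two ends. Suppose the whole of the target is born in the first moment. Its age is then 2.0 h, and the share is 54.6%. Suppose instead that it is born evenly. The mean age is then half the time, and the share is 73.9%.

We expect south-west to lie between these ends, nearer the first than an even birth would put it, because the half-life of electrophile by step 1 alone, 0.68 h, is shorter than the time in the flask. We take that half-life as the mean birth time:

south-west: age 79.2 min, share 67.1%

In north-east the electrophile arrives on average halfway through the feed, and we move the births later by that much:

north-east: age 39.2 min, share 82.1%

South-east delays the free base and leaves the births where they are. We put it between the other two, without a number of our own.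

The forecast gives 74% for south-east, 76% for north-east and 69% for south-west, and names north-east as best: “slow electrophile feed comes out narrowly best because the target forms late”. Our reckoning stands higher than the forecast for north-east and lower for south-west.

The flasks end at 74.8% in south-east, 78.0% in north-east and 70.2% in south-west, which makes north-east the best.

North-east still holds 89.0% of its free base after 2.00 h. Read back through the wear rate, its share gives a mean age of 49.3 min. A neighbour of north-east charged with 0.030 M of free base has a wear rate of 0.00126 /min. With the same age, that gives a share of 94.0%, and the neighbour flask ends at 93.8%.

All constants come from no measurement; the rest is arithmetic.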